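3 amounts of starting material are asked of the 3.0 M flask, and you can reach them through one ratio of rates read from the two earlier runs.

| flask | starting material | precatalyst | remark | time |
|---|---|---|---|---|
| epsilon | 1.5 M (fed, over 25 min) | 3.8 mol% | run made earlier |  |
| beta | 2.2 M (fed, over 25 min) | 3.8 mol% | run made earlier |  |
| flask | 3.0 M (fed, over 25 min) | 3.8 mol% |  | 6.0 h |

- epsilon (time / h: starting material / %, target / %): 0.250: 57.4, 0; 0.667: 87.6, 0.2; 1.33: 73.1, 0; 2.00: 66.1, 0.2; 3.00: 54.3, 0.8; 4.00: 46.8, 1.6
- beta (time / h: starting material / %, target / %): 0.250: 58.3, 0.3; 0.667: 88.1, 0; 1.33: 75.7, 1.0; 2.00: 66.1, 0.9; 3.00: 53.8, 0.1; 4.00: 46.8, 3.0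

(readings scatter by 1 percentage point)

- amount of starting material in percent of the starting material charged, at 80 min, 3.0 h and 6.0 h

- the numbers in the tables scatter by 1 percentage point (one standard deviation)
- percentages count the whole charge, also what has not yet gone in

The epsilon run and the beta run, at 1.5 M and 2.2 M, both read 46.8% at 4.00 h, so I pool them and carry their percent course to the 3.0 M flask, taking 74.4% at 80 min and 54.0% at 3.0 h as read. After the feed, starting material falls with a pseudo-first-order constant k₁ = 0.213 h⁻¹ between 0.667 h and 2.00 h, but the constant k₂ between 2.00 h and 4.00 h is lower, 0.173 h⁻¹. I carry this slowing as a number, 0.809: the retention ρ, the constant of a later window divided by that of the window before it, a ratio of rates whose value belongs to these two windows.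

Assuming that the next window keeps the same ρ, I get 0.140 h⁻¹ for the window up to 6.0 h, and so 35.4% at 6.0 h, which is 2.3 percentage points above what an unchanged k₂ gives. The forecast, which holds that “the percent course therefore looks independent of concentration”, says 74.8%, 54.3% and 37%, so its last value stands above mine. The 3.0 M flask gives 74.4%, 52.8% and 36.8%, within the margin of the forecast.

    2 free catalyst ⇌ resting dimer, settled at all times (K = 20.0 L mol⁻¹)
    precatalyst → free catalyst (k = 0.0320 h⁻¹)
    starting material ⇌ isomer of the product B (K = 1.50, k = 0.280 h⁻¹)
    starting material + free catalyst ⇌ target + free catalyst, rate k4*[starting material]*[free catalyst] forward; the back reaction follows from the equilibrium constant (K = 1.80, k = 1.60 L mol⁻¹ h⁻¹)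
    starting material + free catalyst ⇌ isomer of the product A + free catalyst, rate k5*[starting material]*[free catalyst] forward; the back reaction follows from the equilibrium constant (K = 3.00, k = 3.80 L mol⁻¹ h⁻¹)
    2 free catalyst → spent catalyst (k = 0.730 L mol⁻¹ h⁻¹)

Going from the 46.8% of the earlier runs at 4.00 h to the 36.8% of the 3.0 M flask at 6.0 h gives ρ = 0.696 against k₂, below the 0.809 read from the runs, and in this flask the forward passing of starting material into isomer of the product B, the way back not counted, has a half-life of 2.5 h, shorter than the 6.0 h of the run. The relaxation of starting material and target by its own step has a half-life of 21.8 h at 6.00 h, longer than the run, and at 6.00 h the flask holds 51.7% isomer of the product B against 3.43% target.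

The data stem from a simulated flask on assumed constants; noise was put on by code.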